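## Retrosynthetic overview

1. The target is opened at the two phenols (benzyl ethers, removed last by hydrogenolysis) and at the C3 ester (hexanoyl chloride plus the 2,3-trans dihydroflavonol).
2. The C3–O bond comes from oxygen-atom transfer to C3 of the (2S)-flavanone enol silane, anti to the C2 phenyl, as flavanone 3-hydroxylase does.
3. Ring C (the C2–O1 bond) comes from a catalytic enantioselective 6-endo oxa-Michael closure of the 2'-hydroxychalcone, as chalcone isomerase does; closure and C3 oxygenation are run without isolating the flavanone.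
4. The chalcone comes from a Claisen–Schmidt condensation of benzaldehyde with 4,6-di-O-benzylphloroacetophenone.
5. Ring order: rings A and B are bought; ring C is the only ring formed, followed by C3 oxygenation and O-acylation.

Assumption: a step is one sequence that ends with an isolated compound; stages run through inside it are listed with their not-isolated intermediates.

Note on descriptors: (2S) in compounds 5 and 6 and (2R) in compounds 7 to 12 describe the same spatial arrangement at C2; only the CIP priorities change once C3 carries oxygen.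

## Route

Step 1
Reactants: 1 2,4,6-trihydroxyacetophenone
Product: 2 1-[2,4-bis(benzyloxy)-6-hydroxyphenyl]ethan-1-one
Conditions: BnBr (2.1 equiv), K2CO3 (2.2 equiv), DMF, rt, 16 h
Reagents that add atoms: benzyl bromide, BrCc1ccccc1
Why: Williamson ether synthesis (SN2) in which the para-OH and one ortho-OH are alkylated, while the remaining ortho-OH is held in a strong hydrogen bond to the acetyl carbonyl and stays free; no stereocenter is formed.

Step 2
Reactants: 2 1-[2,4-bis(benzyloxy)-6-hydroxyphenyl]ethan-1-one; 3 benzaldehyde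
Product: 4 (E)-1-[2,4-bis(benzyloxy)-6-hydroxyphenyl]-3-phenylprop-2-en-1-one
Conditions: KOH (50% aq.), EtOH, rt, 36 h; then cold 1 M HCl to pH 4–5, recrystallise
Reagents that add atoms: none
Why: Claisen–Schmidt (crossed aldol) condensation with a non-enolisable aldehyde, where E1cB dehydration gives the E-enone and the strongly basic medium keeps the product as the open chalcone phenoxide, isolated as the chalcone on cold acidification; no stereocenter is formed.

Step 3
Reactants: 4 (E)-1-[2,4-bis(benzyloxy)-6-hydroxyphenyl]-3-phenylprop-2-en-1-one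
Product: 9 (2R,3R)-5,7-bis(benzyloxy)-3-hydroxy-2-phenylchroman-4-one, via (S)-flavanone 5 (not isolated), via silyl enol ether 6 (not isolated), via silyloxy epoxide 7 (not isolated), via 3-silyloxy ketone 8 (not isolated)
Conditions: (a) N-[3,5-bis(trifluoromethyl)phenyl]thiourea of 9-amino-9-deoxy-epi-quinine or 9-amino-9-deoxy-epi-quinidine (10 mol %, pseudoenantiomer giving the (S)-flavanone), PhMe, 0 °C, 48–72 h; (b) Et3N (3 equiv), TMSOTf (1.6 equiv), CH2Cl2, −78 → 0 °C, then cold aq. NaHCO3 wash; (c) mCPBA (1.5 equiv), CH2Cl2, −20 °C; (d) 1 M HCl, THF, 0 °C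
Reagents that add atoms: mCPBA, OOC(=O)c1cccc(Cl)c1 (the C3 oxygen); TMSOTf, C[Si](C)(C)OS(=O)(=O)C(F)(F)F (Me3Si carried in 6–8 only, absent from 9)
Why: Proposed new method: the quinuclidine nitrogen deprotonates the 2'-OH while the thiourea hydrogen-bonds the enone carbonyl, so the phenoxide adds to one face (Si) of Cβ inside a chiral ion pair in a 6-endo-trig intramolecular oxa-Michael addition that sets C2 as S, helped by the 6'-benzyloxy group, which twists the enone and favours ring closure over the reverse reaction; the base-labile flavanone is then trapped without isolation by soft enolisation (no free enolate, so no E1cB ring opening) and Rubottom oxidation, in which the peracid epoxidises the enol silane anti to the C2 phenyl and silyl migration and hydrolysis leave the 3R hydroxyl (2,3-trans, also the thermodynamic epimer); the closest known reactions are the cinchona-alkaloid-catalysed enantioselective oxa-Michael cyclisations of o-tigloylphenols and of ester-activated 2'-hydroxychalcones, and the Rubottom oxidation of chromanone silyl enol ethers.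

Step 4
Reactants: 9 (2R,3R)-5,7-bis(benzyloxy)-3-hydroxy-2-phenylchroman-4-one; 10 hexanoyl chloride
Product: 11 (2R,3R)-5,7-bis(benzyloxy)-4-oxo-2-phenylchroman-3-yl hexanoate
Conditions: pyridine (3 equiv), DMAP (5 mol %), CH2Cl2, 0 °C → rt
Reagents that add atoms: none
Why: DMAP-catalysed O-acylation (nucleophilic acyl substitution) of the only free hydroxyl, in which no bond to C3 is broken and the weak base at low temperature does not enolise C3, so both stereocenters are retained.

Step 5
Reactants: 11 (2R,3R)-5,7-bis(benzyloxy)-4-oxo-2-phenylchroman-3-yl hexanoate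
Product: 12 (2R,3R)-5,7-dihydroxy-4-oxo-2-phenylchroman-3-yl hexanoate (the target)
Conditions: H2 (1 atm), 10% Pd/C, EtOAc, rt, 1–3 h, monitored and stopped at full debenzylation
Reagents that add atoms: none
Why: Catalytic hydrogenolysis of the two aryl benzyl ethers, which under neutral low-pressure conditions is faster than reduction of the aryl ketone or cleavage of the ring C2–O1 bond and leaves the alkyl ester and both stereocenters untouched.

## Compound list

1 | 2,4,6-trihydroxyacetophenone | CC(=O)c1c(O)cc(O)cc1O | starting material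
2 | 1-[2,4-bis(benzyloxy)-6-hydroxyphenyl]ethan-1-one | CC(=O)c1c(O)cc(OCc2ccccc2)cc1OCc1ccccc1 | intermediate
3 | benzaldehyde | O=Cc1ccccc1 | starting material
4 | (E)-1-[2,4-bis(benzyloxy)-6-hydroxyphenyl]-3-phenylprop-2-en-1-one | O=C(/C=C/c1ccccc1)c1c(O)cc(OCc2ccccc2)cc1OCc1ccccc1 | intermediate
5 | (2S)-5,7-bis(benzyloxy)-2-phenylchroman-4-one (di-O-benzylpinocembrin) | O=C1C[C@@H](c2ccccc2)Oc2cc(OCc3ccccc3)cc(OCc3ccccc3)c21 | intermediate
6 | (2S)-5,7-bis(benzyloxy)-2-phenyl-4-[(trimethylsilyl)oxy]-2H-chromene | C[Si](C)(C)OC1=C[C@@H](c2ccccc2)Oc2cc(OCc3ccccc3)cc(OCc3ccccc3)c21 | intermediate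
7 | (2R,3R,4R)-5,7-bis(benzyloxy)-3,4-epoxy-2-phenyl-4-[(trimethylsilyl)oxy]chromane (epoxide oxygen anti to the phenyl) | O3[C@H]1[C@]3(O[Si](C)(C)C)c2c(OCc4ccccc4)cc(OCc4ccccc4)cc2O[C@@H]1c1ccccc1 | intermediate
8 | (2R,3R)-5,7-bis(benzyloxy)-2-phenyl-3-[(trimethylsilyl)oxy]chroman-4-one | C[Si](C)(C)O[C@H]1C(=O)c2c(OCc3ccccc3)cc(OCc3ccccc3)cc2O[C@@H]1c1ccccc1 | intermediate
9 | (2R,3R)-5,7-bis(benzyloxy)-3-hydroxy-2-phenylchroman-4-one (5,7-di-O-benzylpinobanksin, 2,3-trans) | O[C@H]1C(=O)c2c(OCc3ccccc3)cc(OCc3ccccc3)cc2O[C@@H]1c1ccccc1 | intermediate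
10 | hexanoyl chloride | CCCCCC(=O)Cl | starting material
11 | (2R,3R)-5,7-bis(benzyloxy)-4-oxo-2-phenylchroman-3-yl hexanoate | CCCCCC(=O)O[C@H]1C(=O)c2c(OCc3ccccc3)cc(OCc3ccccc3)cc2O[C@@H]1c1ccccc1 | intermediate
12 | (2R,3R)-5,7-dihydroxy-4-oxo-2-phenylchroman-3-yl hexanoate | CCCCCC(=O)O[C@H]1C(=O)c2c(O)cc(O)cc2O[C@@H]1c1ccccc1 | target

## Step count and risks

Total step count: 5. Longest linear sequence: 5 steps (1 → 2 → 4 → 9 → 11 → 12).

**Step 3 (most likely to fail).** The chalcone carries no activating group, so the cyclisation may be slow or give only moderate ee, and the flavanone can reopen if left with base. The sense of induction must be checked on an aliquot of 5 by chiral HPLC and CD. The ee of 9 can be raised by recrystallisation.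

Fallback, from 4 back to 9: the phenol of 4 is capped with MOMCl and NaH in DMF at 0 °C to give (E)-1-[2,4-bis(benzyloxy)-6-(methoxymethoxy)phenyl]-3-phenylprop-2-en-1-one F1. Juliá–Colonna epoxidation (poly-L-leucine, urea–H2O2, DBU, THF, rt) then gives [2,4-bis(benzyloxy)-6-(methoxymethoxy)phenyl][(2R,3S)-3-phenyloxiran-2-yl]methanone F2. HCl in MeOH/THF at 45 °C removes the MOM group, and the freed phenol opens the epoxide at the benzylic carbon in a 6-endo sense with inversion. This gives the 2,3-trans dihydroflavonol 9 directly, with C3 taken from the epoxide with retention.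

**Step 5.** Hydrogenolysis could also cleave the C3–O bond of the α-acyloxy ketone or the benzylic C2–O1 bond, or reduce the ketone.

Fallback, from 9 to 12: 9 is debenzylated first (H2, Pd/C, EtOAc/MeOH, rt) to (2R,3R)-3,5,7-trihydroxy-2-phenylchroman-4-one (pinobanksin) F3. Hexanoyl chloride (2.2 equiv) in pyridine at 0 °C acylates the 3-OH and the 7-OH, while the chelated 5-OH stays free, giving (2R,3R)-3-(hexanoyloxy)-5-hydroxy-4-oxo-2-phenylchroman-7-yl hexanoate F4. The phenolic ester alone is then removed by lipase alcoholysis (immobilised Candida antarctica lipase B, n-BuOH, MTBE, 40 °C), which gives 12.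

**Step 1.** The phloroglucinol ring is prone to C-benzylation and to over-alkylation, so the yield of the dibenzyl ether can be poor.

Fallback, from 1 to 2: 1 is benzylated exhaustively (BnBr 3.5 equiv, K2CO3, DMF, 60 °C) to 1-[2,4,6-tris(benzyloxy)phenyl]ethan-1-one F5. One ortho benzyl group is then removed under chelation control (MgBr2·OEt2, toluene/Et2O, reflux); the magnesium phenoxide chelate that forms protects the second ortho ether, and the product is 2.

## Further compounds

F1 | step 3 | (E)-1-[2,4-bis(benzyloxy)-6-(methoxymethoxy)phenyl]-3-phenylprop-2-en-1-one | COCOc1cc(OCc2ccccc2)cc(OCc2ccccc2)c1C(=O)/C=C/c1ccccc1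
F2 | step 3 | [2,4-bis(benzyloxy)-6-(methoxymethoxy)phenyl][(2R,3S)-3-phenyloxiran-2-yl]methanone | O1[C@H]([C@@H]1c1ccccc1)C(=O)c1c(OCOC)cc(OCc2ccccc2)cc1OCc1ccccc1
F3 | step 5 | (2R,3R)-3,5,7-trihydroxy-2-phenylchroman-4-one (pinobanksin) | O[C@H]1C(=O)c2c(O)cc(O)cc2O[C@@H]1c1ccccc1
F4 | step 5 | (2R,3R)-3-(hexanoyloxy)-5-hydroxy-4-oxo-2-phenylchroman-7-yl hexanoate | CCCCCC(=O)O[C@H]1C(=O)c2c(O)cc(OC(=O)CCCCC)cc2O[C@@H]1c1ccccc1
F5 | step 1 | 1-[2,4,6-tris(benzyloxy)phenyl]ethan-1-one | CC(=O)c1c(OCc2ccccc2)cc(OCc2ccccc2)cc1OCc1ccccc1
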